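## Retrosynthetic overview

1. Labdane numbering is used: ring A = C1–C5/C10, ring B = C5–C10, cyclobutane (ring C) = C8, C9, C14, C15, cyclopentane (ring D) = C9, C11, C12, C13, C14; methyls C16 (on C13), C17 (on C8), C18/C19 (on C4), C20 (on C10).
2. Enabling feature: ring C carries the C7 ketone on C8 and shares its C9–C14 edge with ring D, so that C9 (β to the ketone) is tied to C14 through the three-atom bridge C11–C12–C13. This is the retron of an intramolecular enone–alkene [2+2] photocycloaddition.
3. Key disconnection: C9–C14 (closes ring D) together with C8–C15, leading back to bicyclic dienone 11, (13S)-6β-acetoxy-13-hydroxylabda-8,14-dien-7-one, an isomer of the target with two rings and three stereocentres fewer.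
4. Dienone 11 is traced to larixol 1, which supplies rings A and B, all twenty skeletal carbons and the 13S carbinol. C6 is inverted by oxidation and α-face reduction, then acetylated, and a singlet-oxygen ene/Kornblum–DeLaMare sequence turns the Δ7 alkene into the Δ8-7-one.
5. Ring order: rings A and B come with the starting material; ring D is closed in the final ring-forming step (the key step), the same light-driven event completing ring C; no ring is formed afterwards.

Key step: step 8

Assumption: larixol, a diterpene diol from larch oleoresin sold as a research chemical, is taken as the commercially available, enantiopure starting material, with the configuration (13S)-labda-8(17),14-diene-6α,13-diol.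

## Route

Step 1
Reactants: 1 larixol
Product: 2 (13S)-13-hydroxylabda-8(17),14-dien-6-one
Conditions: Dess–Martin periodinane, pyridine, CH2Cl2, 0 °C → rt
Reagents that add atoms: none
Why: Dess–Martin oxidation should convert the only secondary alcohol (6α-OH) into the ketone, while the tertiary allylic 13-OH cannot be oxidised and is not transposed under these non-acidic conditions.

Step 2
Reactants: 2 (13S)-13-hydroxylabda-8(17),14-dien-6-one
Product: 3 (13S)-13-(triethylsilyloxy)labda-8(17),14-dien-6-one
Conditions: Et3SiOTf, 2,6-lutidine, CH2Cl2, −78 °C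
Reagents that add atoms: triethylsilyl trifluoromethanesulfonate, CC[Si](CC)(CC)OS(=O)(=O)C(F)(F)F
Why: Silyl triflate silylation of the tertiary allylic alcohol protects O-13 against conjugate addition in step 3 and against acetylation in step 5, and any premature double-bond migration is harmless because step 3 brings it about anyway.

Step 3
Reactants: 3 (13S)-13-(triethylsilyloxy)labda-8(17),14-dien-6-one
Product: 4 (13S)-13-(triethylsilyloxy)labda-7,14-dien-6-one
Conditions: DBU (cat.), CH2Cl2, rt
Reagents that add atoms: none
Why: Base-mediated isomerisation of the β,γ-unsaturated ketone through its dienolate should give the thermodynamically favoured conjugated Δ7-enone; the trans ring fusion at C5 is the stable one and the C9 centre is erased later in any case.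

Step 4
Reactants: 4 (13S)-13-(triethylsilyloxy)labda-7,14-dien-6-one
Product: 5 (13S)-13-(triethylsilyloxy)labda-7,14-dien-6β-ol
Conditions: NaBH4, CeCl3·7H2O, MeOH, −40 → 0 °C
Reagents that add atoms: none
Why: Luche 1,2-reduction should deliver hydride to the α face of C6, because the β face is shielded by the syn-axial methyls C19 and C20, which sets the axial 6β-hydroxyl.

Step 5
Reactants: 5 (13S)-13-(triethylsilyloxy)labda-7,14-dien-6β-ol
Product: 7 (13S)-13-(triethylsilyloxy)labda-7,14-dien-6β-yl acetate, via lithium 6β-alkoxide 6 (not isolated)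
Conditions: LiN(SiMe3)2, THF, −78 °C; then Ac2O, −78 → 0 °C
Reagents that add atoms: acetic anhydride, CC(=O)OC(C)=O
Why: O-acylation of a preformed lithium alkoxide is chosen because the axial 6β-hydroxyl, flanked 1,3-diaxially by C19 and C20, is expected to be sluggish under amine-catalysed acetylation; the C6 configuration is untouched.

Step 6
Reactants: 7 (13S)-13-(triethylsilyloxy)labda-7,14-dien-6β-yl acetate
Product: 10 (13S)-6β-acetoxy-13-(triethylsilyloxy)labda-8,14-dien-7-one, via 7α-hydroperoxide 8 (not isolated), via 7α-peracetate 9 (not isolated)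
Conditions: O2, tetraphenylporphyrin (cat.), hν (visible), CH2Cl2, 0 °C; then Ac2O, pyridine, DMAP (cat.), 0 °C → rt
Reagents that add atoms: dioxygen (used as singlet oxygen), O=O
Why: In the Schenck ene reaction, singlet oxygen should add to C7 from the α face (the β face is blocked by the pseudoaxial 6β-acetate and C20) and abstract the pseudoaxial allylic H-9α, which lies perpendicular to the alkene plane on its disubstituted side, so the double bond moves to C8=C9; Kornblum–DeLaMare dehydration of the acetylated secondary hydroperoxide then gives the enone, so the transient C7 centre does not matter.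

Step 7
Reactants: 10 (13S)-6β-acetoxy-13-(triethylsilyloxy)labda-8,14-dien-7-one
Product: 11 (13S)-6β-acetoxy-13-hydroxylabda-8,14-dien-7-one
Conditions: HF·pyridine, pyridine, THF, 0 °C → rt
Reagents that add atoms: none
Why: Fluoride-mediated cleavage of the triethylsilyl ether under buffered, non-basic conditions should leave the α'-acetoxy enone intact and avoid conjugate addition of the freed 13-OH to C9.

Step 8
Reactants: 11 (13S)-6β-acetoxy-13-hydroxylabda-8,14-dien-7-one
Product: 12 target CNP0330581.1, (13S)-6β-acetoxy-13-hydroxy-8,15:9,14-dicyclolabdan-7-one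
Conditions: hν (365 nm), degassed MeCN (5 mM), rt
Reagents that add atoms: none
Why: Intramolecular enone–alkene [2+2] photocycloaddition: n→π* excitation and intersystem crossing give the enone triplet, whose β-carbon C9 bonds to the internal vinyl carbon C14 (rule of five, 5-exo closure of cyclopentane C9–C11–C12–C13–C14), and the resulting 1,4-biradical (tertiary α-keto radical at C8, primary radical at C15) undergoes spin inversion and C8–C15 recombination, which completes the cyclobutane. The closest known reaction type is the photocycloaddition of 2-alkyl-3-(pent-4-enyl)cyclohex-2-enones, which gives linearly fused 6-4-5 adducts with adjacent quaternary carbons. C9 is set by attack of the tethered vinyl group on the α face of ring B, anti to the axial C20 methyl on the neighbouring C10 (the 6β-acetate shields the same β face); C8 follows because C15 is held on the α face by the new C9–C14 bond and closes to the cis-fused cyclobutane, leaving C17 β; C14 follows because the bicyclo[3.2.0]heptane can only be cis-fused, and the existing 13S centre then places the hydroxyl exo. The step needs straight rather than crossed regiochemistry, secured by the three-atom tether (1,5- rather than 1,6-closure); α- rather than β-facial attack, secured by C20; and excitation of the enone alone, secured by irradiating at 365 nm, where the acetate and the saturated ketone product hardly absorb. All atoms of 11 are retained, so this isomerisation creates two rings, three stereocentres and two of the three contiguous quaternary carbons (C8, C9).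

## Compound list

1 | larixol, (13S)-labda-8(17),14-diene-6α,13-diol (5α-H, 9α-H, 10β-CH3) | O[C@H]1CC(=C)[C@H](CC[C@](C)(O)C=C)[C@@]2(C)CCCC(C)(C)[C@H]12 | starting material
2 | (13S)-13-hydroxylabda-8(17),14-dien-6-one | O=C1CC(=C)[C@H](CC[C@](C)(O)C=C)[C@@]2(C)CCCC(C)(C)[C@H]12 | intermediate
3 | (13S)-13-(triethylsilyloxy)labda-8(17),14-dien-6-one | O=C1CC(=C)[C@H](CC[C@](C)(O[Si](CC)(CC)CC)C=C)[C@@]2(C)CCCC(C)(C)[C@H]12 | intermediate
4 | (13S)-13-(triethylsilyloxy)labda-7,14-dien-6-one | O=C1C=C(C)[C@H](CC[C@](C)(O[Si](CC)(CC)CC)C=C)[C@@]2(C)CCCC(C)(C)[C@H]12 | intermediate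
5 | (13S)-13-(triethylsilyloxy)labda-7,14-dien-6β-ol | O[C@@H]1C=C(C)[C@H](CC[C@](C)(O[Si](CC)(CC)CC)C=C)[C@@]2(C)CCCC(C)(C)[C@H]12 | intermediate
6 | lithium (13S)-13-(triethylsilyloxy)labda-7,14-dien-6β-olate (not isolated) | [Li+].[O-][C@@H]1C=C(C)[C@H](CC[C@](C)(O[Si](CC)(CC)CC)C=C)[C@@]2(C)CCCC(C)(C)[C@H]12 | intermediate
7 | (13S)-13-(triethylsilyloxy)labda-7,14-dien-6β-yl acetate | CC(=O)O[C@@H]1C=C(C)[C@H](CC[C@](C)(O[Si](CC)(CC)CC)C=C)[C@@]2(C)CCCC(C)(C)[C@H]12 | intermediate
8 | (13S)-6β-acetoxy-7α-hydroperoxy-13-(triethylsilyloxy)labda-8,14-diene (not isolated) | CC(=O)O[C@@H]1[C@@H](OO)C(C)=C(CC[C@](C)(O[Si](CC)(CC)CC)C=C)[C@@]2(C)CCCC(C)(C)[C@H]12 | intermediate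
9 | (13S)-6β-acetoxy-7α-(acetylperoxy)-13-(triethylsilyloxy)labda-8,14-diene (not isolated) | CC(=O)O[C@@H]1[C@@H](OOC(C)=O)C(C)=C(CC[C@](C)(O[Si](CC)(CC)CC)C=C)[C@@]2(C)CCCC(C)(C)[C@H]12 | intermediate
10 | (13S)-6β-acetoxy-13-(triethylsilyloxy)labda-8,14-dien-7-one | CC(=O)O[C@@H]1C(=O)C(C)=C(CC[C@](C)(O[Si](CC)(CC)CC)C=C)[C@@]2(C)CCCC(C)(C)[C@H]12 | intermediate
11 | (13S)-6β-acetoxy-13-hydroxylabda-8,14-dien-7-one | CC(=O)O[C@@H]1C(=O)C(C)=C(CC[C@](C)(O)C=C)[C@@]2(C)CCCC(C)(C)[C@H]12 | intermediate
12 | CNP0330581.1, (13S)-6β-acetoxy-13-hydroxy-8,15:9,14-dicyclolabdan-7-one (C8–C15 and C9–C14 bonds both α, 17-CH3 β, C11 β, H-14 on the cyclobutane face of C7/C10, 13-OH exo) | CC(=O)O[C@@H]1C(=O)[C@@]2(C)C[C@H]3[C@@]2(CC[C@]3(C)O)[C@@]2(C)CCCC(C)(C)[C@H]12 | target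

## Step count and risks

Total step count: 8. Longest linear sequence: 8 steps (from larixol 1).

**Step 6.** The ene reaction may abstract hydrogen from the C17 methyl group instead of H-9α, or the allylic hydroperoxide may rearrange or undergo Hock-type cleavage before it is dehydrated; either would erode the yield of the Δ8-7-one. The fallback sets out from 7 and returns at 10. Epoxidation with mCPBA (CH2Cl2, 0 °C), which should pick the trisubstituted alkene over the vinyl group and the open α face, should give the 7α,8α-epoxide F1. Cp2TiCl (from Cp2TiCl2 and Mn dust, THF) should open F1 homolytically to the tertiary C8 radical, which after trapping by a second Cp2TiCl and β-hydride elimination should give the exocyclic allylic alcohol F2. Dess–Martin oxidation should give the exocyclic enone F3, and RhCl3·3H2O (cat., EtOH, 70 °C) should move the double bond into the ring to give enone 10.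

**Step 8.** Attack on the β face, photodeconjugation of the enone through γ-hydrogen abstraction, or α-cleavage of the strained cyclobutyl ketone on over-irradiation may compete with the desired closure. The fallback sets out from hydroperoxide 8 (generated from 7 as in step 6) and returns at 12. It replaces the enone triplet by a copper–diene complex and postpones ketone formation. Reduction of 8 with PPh3 should give the 7α-alcohol F4, and HF·pyridine should give the 7α,13-diol F5. CuOTf-catalysed [2+2] photobicyclisation of the 1,6-diene (hν 254 nm, Et2O), with the 7α-hydroxyl holding copper on the α face, should give the tetracyclic 7α-alcohol F6; this is the weakest link, since copper binds a tetrasubstituted alkene poorly. Dess–Martin oxidation of the only secondary alcohol of F6 should then give 12.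

**Step 5.** Acylation of the hindered axial alkoxide may stall, or the allylic alkoxide may decompose on warming. The fallback sets out from 4 and returns at 7, bypassing 5 and 6. Reduction of 4 with i-Bu2AlH (CH2Cl2, −78 °C) from the α face should give the diisobutylaluminium 6β-alkoxide F7, which is acetylated in the same flask with Ac2O, pyridine and DMAP (−78 → 0 °C) to give 7.

## Further compounds

F1 | step 6 | (13S)-6β-acetoxy-7α,8α-epoxy-13-(triethylsilyloxy)labd-14-ene | CC(=O)O[C@@H]1[C@H]2O[C@@]2(C)[C@H](CC[C@](C)(O[Si](CC)(CC)CC)C=C)[C@@]3(C)CCCC(C)(C)[C@H]13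
F2 | step 6 | (13S)-6β-acetoxy-13-(triethylsilyloxy)labda-8(17),14-dien-7α-ol | CC(=O)O[C@@H]1[C@@H](O)C(=C)[C@H](CC[C@](C)(O[Si](CC)(CC)CC)C=C)[C@@]2(C)CCCC(C)(C)[C@H]12
F3 | step 6 | (13S)-6β-acetoxy-13-(triethylsilyloxy)labda-8(17),14-dien-7-one | CC(=O)O[C@@H]1C(=O)C(=C)[C@H](CC[C@](C)(O[Si](CC)(CC)CC)C=C)[C@@]2(C)CCCC(C)(C)[C@H]12
F4 | step 8 | (13S)-6β-acetoxy-13-(triethylsilyloxy)labda-8,14-dien-7α-ol | CC(=O)O[C@@H]1[C@@H](O)C(C)=C(CC[C@](C)(O[Si](CC)(CC)CC)C=C)[C@@]2(C)CCCC(C)(C)[C@H]12
F5 | step 8 | (13S)-6β-acetoxylabda-8,14-diene-7α,13-diol | CC(=O)O[C@@H]1[C@@H](O)C(C)=C(CC[C@](C)(O)C=C)[C@@]2(C)CCCC(C)(C)[C@H]12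
F6 | step 8 | (13S)-6β-acetoxy-8,15:9,14-dicyclolabdane-7α,13-diol (ring fusion as in 12) | CC(=O)O[C@@H]1[C@@H](O)[C@@]2(C)C[C@H]3[C@@]2(CC[C@]3(C)O)[C@@]2(C)CCCC(C)(C)[C@H]12
F7 | step 5 | diisobutylaluminium (13S)-13-(triethylsilyloxy)labda-7,14-dien-6β-olate | CC(C)C[Al](CC(C)C)O[C@@H]1C=C(C)[C@H](CC[C@](C)(O[Si](CC)(CC)CC)C=C)[C@@]2(C)CCCC(C)(C)[C@H]12
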